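**Retrosynthetic overview**
1. Target 12 ⇐ 11 (hydrogenolysis of two benzyl ethers) ⇐ chroman-3-one 10 (CBS reduction sets C3) ⇐ dihydrobenzofuran 8 (ring expansion).
2. Key disconnection: the pyran ring (O1–C2–C3–C4–C4a–C8a) is made from the five-membered ring of a 2,2-dimethyl-3-methylidene-2,3-dihydrobenzofuran (O1–C2–C3–C3a–C7a). An iodine(III)-induced oxidative 1,2-shift moves the aryl carbon from C3 to the exocyclic CH2, which becomes C4, while C3 becomes the ketone.
3. The five-membered ring comes in one step from Pd-catalysed heteroannulation of o-iodophenol 5 with 3-methylbuta-1,2-diene; the three allene carbons become C2, C3 and C4 of the target.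
4. Regiochemistry is fixed before any ring is made: C2v-symmetric 2,4,6-trihydroxytoluene is acylated (one product), the 4'-OH is benzylated and the only free ring carbon is iodinated, so only the oxygen ortho to the acyl group can close the ring. Ring order: arene (bought) → dihydrofuran (step 4) → pyran (step 6).
5. Enabling feature: C3 of the furan ring is bonded to arene carbon C3a, which has oxygen on both ortho carbons (O1 on C7a, OBn on C4) and on the para carbon (C6). The cation at C3 therefore forms readily and this aryl carbon migrates far better than the quaternary C2, which has no hydrogen and blocks alkene isomerisation.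

Key step: step 6

Remark on the chemistry: CIP analysis of the given SMILES assigns (S) to the carbinol carbon (C3 of the chroman). Benzofuran numbering is used for 7 and 8, chroman numbering for 9–12.

**Step 1**
Reactants: 1 2,4,6-trihydroxytoluene; 2 3-phenylpropanoyl chloride
Product: 3 1-(2,4,6-trihydroxy-3-methylphenyl)-3-phenylpropan-1-one
Conditions: AlCl3 (3 equiv), PhNO2, 0 °C → 60 °C; aq. HCl
Reagents that add atoms: none
Why: Friedel–Crafts acylation; the two free ring carbons of 1 are equivalent, so a single mono-ketone should form, and the chelated aryl ketone deactivates the ring towards a second acylation.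

**Step 2**
Reactants: 3 1-(2,4,6-trihydroxy-3-methylphenyl)-3-phenylpropan-1-one
Product: 4 1-[4-(benzyloxy)-2,6-dihydroxy-3-methylphenyl]-3-phenylpropan-1-one
Conditions: BnBr (1.05 equiv), K2CO3 (1.1 equiv), acetone, reflux
Reagents that add atoms: benzyl bromide, BrCc1ccccc1
Why: Williamson etherification; the 4'-OH, para to the carbonyl and outside the hydrogen bond to C=O, is the most acidic phenol and should be alkylated first with one equivalent of base and bromide.

**Step 3**
Reactants: 4 1-[4-(benzyloxy)-2,6-dihydroxy-3-methylphenyl]-3-phenylpropan-1-one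
Product: 5 1-[4-(benzyloxy)-2,6-dihydroxy-3-iodo-5-methylphenyl]-3-phenylpropan-1-one
Conditions: NIS (1.05 equiv), DMF, 0 °C → rt
Reagents that add atoms: N-iodosuccinimide, O=C1CCC(=O)N1I
Why: Electrophilic aromatic iodination at the only unsubstituted ring carbon, which is activated by three oxygens.

**Step 4**
Reactants: 5 1-[4-(benzyloxy)-2,6-dihydroxy-3-iodo-5-methylphenyl]-3-phenylpropan-1-one; 6 3-methylbuta-1,2-diene
Product: 7 1-[4-(benzyloxy)-6-hydroxy-2,2,5-trimethyl-3-methylidene-2,3-dihydro-1-benzofuran-7-yl]-3-phenylpropan-1-one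
Conditions: Pd(OAc)2 (5 mol %), PPh3 (10 mol %), K2CO3 (3 equiv), n-Bu4NCl (1 equiv), 6 (5 equiv), DMF, 80 °C, sealed tube
Reagents that add atoms: none
Why: Larock heteroannulation of a 1,2-diene: oxidative addition and carbopalladation place the aryl group on the central allene carbon, and 5-exo attack of the neighbouring phenoxide (the 4'-oxygen is blocked) on the more substituted terminus of the π-allylpalladium should give the 2,2-dimethyl-3-methylidene ring.

**Step 5**
Reactants: 7 1-[4-(benzyloxy)-6-hydroxy-2,2,5-trimethyl-3-methylidene-2,3-dihydro-1-benzofuran-7-yl]-3-phenylpropan-1-one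
Product: 8 1-[4,6-bis(benzyloxy)-2,2,5-trimethyl-3-methylidene-2,3-dihydro-1-benzofuran-7-yl]-3-phenylpropan-1-one
Conditions: BnBr (1.5 equiv), K2CO3 (2 equiv), n-Bu4NI (10 mol %), DMF, 60 °C
Reagents that add atoms: benzyl bromide, BrCc1ccccc1
Why: Williamson etherification of the remaining chelated phenol under slightly forcing conditions, so that no free phenol meets the iodine(III) oxidant of step 6.

**Step 6**
Reactants: 8 1-[4,6-bis(benzyloxy)-2,2,5-trimethyl-3-methylidene-2,3-dihydro-1-benzofuran-7-yl]-3-phenylpropan-1-one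
Product: 10 5,7-bis(benzyloxy)-2,2,6-trimethyl-8-(3-phenylpropanoyl)-2H-chromen-3(4H)-one, via dimethyl ketal 9 (not isolated)
Conditions: PhI(OH)OTs (1.1 equiv), MeOH–H2O 95:5/CH2Cl2, 0 °C → rt; then 1 M HCl, THF, rt
Reagents that add atoms: water, O (supplies the C3 carbonyl oxygen when ketal 9 is hydrolysed); methanol, CO (its methoxy groups appear only in 9)
Why: The electrophilic iodane adds to the exocyclic CH2, and the tertiary benzylic cation at C3 is captured by methanol; loss of iodobenzene from the CH2–I(III) unit is then accompanied by a 1,2-shift of the aryl carbon C3a from C3 to that CH2, and the resulting methoxy-oxocarbenium gives ketal 9, which is hydrolysed to 10. The closest known reaction is the Koser-reagent (HTIB) oxidative ring expansion of 1-methylidene benzocycloalkanes to β-benzocycloalkenones. No ring is closed by cyclisation: the six-membered ring (O1, C2, C3, C4, C4a, C8a) arises by ring enlargement of the five-membered ring (O1, C2, C3, C3a, C7a) through the 1,2-aryl shift. No stereocentre is formed. The step needs aryl rather than alkyl migration, which the ortho,ortho',para-oxygenated aryl carbon secures against the quaternary C2. It also needs the oxidant to attack the alkene rather than the arene, which the fully substituted, acyl-bearing and benzyl-protected ring secures.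

**Step 7**
Reactants: 10 5,7-bis(benzyloxy)-2,2,6-trimethyl-8-(3-phenylpropanoyl)-2H-chromen-3(4H)-one
Product: 11 1-[(3S)-5,7-bis(benzyloxy)-3-hydroxy-2,2,6-trimethyl-3,4-dihydro-2H-chromen-8-yl]-3-phenylpropan-1-one
Conditions: (R)-Me-CBS (20 mol %), BH3·SMe2 (0.7 equiv), THF, −20 °C; MeOH
Reagents that add atoms: none
Why: Corey–Bakshi–Shibata reduction: the (R)-oxazaborolidine–borane complex should bind the C3 ketone with the quaternary C2 as the large group and deliver hydride to the Re face to give (3S), while the C8 aryl ketone, flanked by two ortho substituents, should react much more slowly.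

**Step 8**
Reactants: 11 1-[(3S)-5,7-bis(benzyloxy)-3-hydroxy-2,2,6-trimethyl-3,4-dihydro-2H-chromen-8-yl]-3-phenylpropan-1-one
Product: 12 1-[(3S)-3,5,7-trihydroxy-2,2,6-trimethyl-3,4-dihydro-2H-chromen-8-yl]-3-phenylpropan-1-one
Conditions: H2 (1 atm), 10% Pd/C, EtOAc–MeOH, rt
Reagents that add atoms: none
Why: Hydrogenolysis of both benzyl ethers; the electron-rich aryl ketone, the tertiary-alkyl aryl ether and the non-benzylic carbinol should be inert, so C3 is not touched.

**Compound list**
1 | 2,4,6-trihydroxytoluene | Cc1c(O)cc(O)cc1O | starting material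
2 | 3-phenylpropanoyl chloride | O=C(Cl)CCc1ccccc1 | starting material
3 | 1-(2,4,6-trihydroxy-3-methylphenyl)-3-phenylpropan-1-one | Cc1c(O)cc(O)c(C(=O)CCc2ccccc2)c1O | intermediate
4 | 1-[4-(benzyloxy)-2,6-dihydroxy-3-methylphenyl]-3-phenylpropan-1-one | Cc1c(OCc2ccccc2)cc(O)c(C(=O)CCc2ccccc2)c1O | intermediate
5 | 1-[4-(benzyloxy)-2,6-dihydroxy-3-iodo-5-methylphenyl]-3-phenylpropan-1-one | Cc1c(OCc2ccccc2)c(I)c(O)c(C(=O)CCc2ccccc2)c1O | intermediate
6 | 3-methylbuta-1,2-diene | C=C=C(C)C | starting material
7 | 1-[4-(benzyloxy)-6-hydroxy-2,2,5-trimethyl-3-methylidene-2,3-dihydro-1-benzofuran-7-yl]-3-phenylpropan-1-one | C=C1c2c(OCc3ccccc3)c(C)c(O)c(C(=O)CCc3ccccc3)c2OC1(C)C | intermediate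
8 | 1-[4,6-bis(benzyloxy)-2,2,5-trimethyl-3-methylidene-2,3-dihydro-1-benzofuran-7-yl]-3-phenylpropan-1-one | C=C1c2c(OCc3ccccc3)c(C)c(OCc3ccccc3)c(C(=O)CCc3ccccc3)c2OC1(C)C | intermediate
9 | 1-[5,7-bis(benzyloxy)-3,3-dimethoxy-2,2,6-trimethyl-3,4-dihydro-2H-chromen-8-yl]-3-phenylpropan-1-one | COC1(OC)Cc2c(OCc3ccccc3)c(C)c(OCc3ccccc3)c(C(=O)CCc3ccccc3)c2OC1(C)C | intermediate (not isolated)
10 | 5,7-bis(benzyloxy)-2,2,6-trimethyl-8-(3-phenylpropanoyl)-2H-chromen-3(4H)-one | O=C1Cc2c(OCc3ccccc3)c(C)c(OCc3ccccc3)c(C(=O)CCc3ccccc3)c2OC1(C)C | intermediate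
11 | 1-[(3S)-5,7-bis(benzyloxy)-3-hydroxy-2,2,6-trimethyl-3,4-dihydro-2H-chromen-8-yl]-3-phenylpropan-1-one | Cc1c(OCc3ccccc3)c2c(c(C(=O)CCc3ccccc3)c1OCc1ccccc1)OC(C)(C)[C@@H](O)C2 | intermediate
12 | 1-[(3S)-3,5,7-trihydroxy-2,2,6-trimethyl-3,4-dihydro-2H-chromen-8-yl]-3-phenylpropan-1-one | Cc1c(O)c2c(c(C(=O)CCc3ccccc3)c1O)OC(C)(C)[C@@H](O)C2 | target

**Total step count:** 8. **Longest linear sequence:** 8 steps (1 → 12).

**Steps most likely to fail**

Step 6. The oxidant may be diverted to the electron-rich ring or the benzyl ethers, the new enolisable ketone may be α-tosyloxylated, or methanol may take part instead of the aryl shift (vicinal dimethoxylation). The fallback sets out from 8 and returns at 10. NBS in aqueous THF should give the bromohydrin 1-[4,6-bis(benzyloxy)-3-(bromomethyl)-3-hydroxy-2,2,5-trimethyl-2,3-dihydro-1-benzofuran-7-yl]-3-phenylpropan-1-one F1, with water entering at the tertiary benzylic carbon. Silver(I) tetrafluoroborate in CH2Cl2 then removes bromide and should trigger the Tiffeneau-type semipinacol shift of the same aryl carbon, giving 10 without a hypervalent iodine reagent.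

Step 4. Oxidative addition at the doubly ortho-substituted C–I bond may be slow and give way to hydrodeiodination, or the phenoxide may attack the unsubstituted terminus of the π-allyl intermediate. The fallback sets out from 4 and returns at 8; it builds the five-membered ring as a ketone and methylenates it. Mixed-anhydride Friedel–Crafts acylation of 4 with 2-bromo-2-methylpropanoic acid and trifluoroacetic anhydride, which spares the benzyl ether, should give 1-[4-(benzyloxy)-3-(2-bromo-2-methylpropanoyl)-2,6-dihydroxy-5-methylphenyl]-3-phenylpropan-1-one F2 at the only free ring carbon. K2CO3 in acetone should close the ring through the one free ortho-oxygen to 4-(benzyloxy)-6-hydroxy-2,2,5-trimethyl-7-(3-phenylpropanoyl)-1-benzofuran-3(2H)-one F3. Benzylation (BnBr, K2CO3, DMF) gives 4,6-bis(benzyloxy)-2,2,5-trimethyl-7-(3-phenylpropanoyl)-1-benzofuran-3(2H)-one F4. Wittig methylenation with Ph3P=CH2 at the ring ketone (the other ketone is shielded by two ortho substituents) then gives 8.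

Step 7. Facial discrimination may be insufficient, or the C8 aryl ketone may be reduced as well. The fallback sets out from 10 and returns at 11; it replaces the enantioselective reduction by a resolution. NaBH4 in MeOH at 0 °C should give racemic 1-[5,7-bis(benzyloxy)-3-hydroxy-2,2,6-trimethyl-3,4-dihydro-2H-chromen-8-yl]-3-phenylpropan-1-one F5. Esterification with (S)-O-acetylmandelic acid (DCC, DMAP) gives two diastereomeric esters, from which (3S)-5,7-bis(benzyloxy)-2,2,6-trimethyl-8-(3-phenylpropanoyl)-3,4-dihydro-2H-chromen-3-yl (2S)-2-(acetyloxy)-2-phenylacetate F6 is separated by chromatography or crystallisation. LiOH in aqueous THF releases 11. The other diastereomer can be saponified and reoxidised to 10 for recycling.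

**Further compounds**
F1 | step 6 | 1-[4,6-bis(benzyloxy)-3-(bromomethyl)-3-hydroxy-2,2,5-trimethyl-2,3-dihydro-1-benzofuran-7-yl]-3-phenylpropan-1-one (racemic) | OC1(CBr)c2c(OCc3ccccc3)c(C)c(OCc3ccccc3)c(C(=O)CCc3ccccc3)c2OC1(C)C
F2 | step 4 | 1-[4-(benzyloxy)-3-(2-bromo-2-methylpropanoyl)-2,6-dihydroxy-5-methylphenyl]-3-phenylpropan-1-one | Cc1c(OCc2ccccc2)c(C(=O)C(C)(C)Br)c(O)c(C(=O)CCc2ccccc2)c1O
F3 | step 4 | 4-(benzyloxy)-6-hydroxy-2,2,5-trimethyl-7-(3-phenylpropanoyl)-1-benzofuran-3(2H)-one | O=C1c2c(OCc3ccccc3)c(C)c(O)c(C(=O)CCc3ccccc3)c2OC1(C)C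
F4 | step 4 | 4,6-bis(benzyloxy)-2,2,5-trimethyl-7-(3-phenylpropanoyl)-1-benzofuran-3(2H)-one | O=C1c2c(OCc3ccccc3)c(C)c(OCc3ccccc3)c(C(=O)CCc3ccccc3)c2OC1(C)C
F5 | step 7 | 1-[5,7-bis(benzyloxy)-3-hydroxy-2,2,6-trimethyl-3,4-dihydro-2H-chromen-8-yl]-3-phenylpropan-1-one (racemic) | Cc1c(OCc3ccccc3)c2c(c(C(=O)CCc3ccccc3)c1OCc1ccccc1)OC(C)(C)C(O)C2
F6 | step 7 | (3S)-5,7-bis(benzyloxy)-2,2,6-trimethyl-8-(3-phenylpropanoyl)-3,4-dihydro-2H-chromen-3-yl (2S)-2-(acetyloxy)-2-phenylacetate | Cc1c(OCc3ccccc3)c2c(c(C(=O)CCc3ccccc3)c1OCc1ccccc1)OC(C)(C)[C@@H](OC(=O)[C@@H](OC(C)=O)c1ccccc1)C2
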